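**Target:** gnetucleistol F is the trans-(2R,3S)-2-aryl-3-hydroxymethyl-2,3-dihydrobenzofuran.

**Retrosynthetic overview**
1. Target 18 ⇐ global desilylation of the tetra-TIPS ether 17.
2. 17 ⇐ one-pot intramolecular inverse-demand [4+2] of pyridazine 14 with its tethered vinyl group, N2 loss and dehydrogenation. The pyridazine is a sacrificial four-carbon diene, and the dihydrofuran ring and the central benzene ring close together.
3. 14 ⇐ SNAr C–O coupling of the chiral homoallylic alcohol 5 with chloropyridazine 12.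
4. 5 ⇐ Ir-catalysed anti-(hydroxymethyl)allylation of O-TIPS syringaldehyde, which sets both stereocentres. 12 ⇐ site-selective Suzuki coupling of 3,6-dichloro-4-methoxypyridazine with a styrylboronate made from 3,5-dihydroxybenzaldehyde.
5. Ring order: both outer arenes and the pyridazine are bought; the furan ring and the central benzene ring are formed last, in the same operation.

Assumption: (R)-SEGPHOS is taken to give the (1R,2S)-diol in step 2; if the first run gives the antipode, (S)-SEGPHOS is used and nothing else changes.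

**Route**

Step 1
Reactants: 1 syringaldehyde
Product: 2 3,5-dimethoxy-4-(triisopropylsilyloxy)benzaldehyde
Conditions: TIPSCl (1.2 equiv), imidazole (2.5 equiv), DMAP (cat.), DMF, 40 °C
Reagents that add atoms: triisopropylsilyl chloride, CC(C)[Si](Cl)(C(C)C)C(C)C
Why: Imidazole-mediated O-silylation masks the only acidic phenol of this half so that no phenoxide is present in the later base-mediated steps.

Step 2
Reactants: 2 3,5-dimethoxy-4-(triisopropylsilyloxy)benzaldehyde; 3 racemic 4-vinyl-1,3-dioxolan-2-one (vinyl ethylene carbonate)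
Product: 4 (1R,2S)-1-[3,5-dimethoxy-4-(triisopropylsilyloxy)phenyl]-2-vinylpropane-1,3-diol
Conditions: [Ir(cod)Cl]2 (2.5 mol %), (R)-SEGPHOS (5 mol %), 4-cyano-3-nitrobenzoic acid (10 mol %), K3PO4 (5 mol %), i-PrOH (2 equiv), THF, 90 °C
Reagents that add atoms: none
Why: Krische iridium-catalysed transfer-hydrogenative carbonyl (hydroxymethyl)allylation, in which ionisation and decarboxylation of either enantiomer of 3 give the same (E)-σ-allyl iridium alkoxide that adds to the aldehyde through a closed chair transition state, so the anti relationship comes from the allyl geometry and the absolute (1R,2S) configuration from the chiral bisphosphine.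

Step 3
Reactants: 4 (1R,2S)-1-[3,5-dimethoxy-4-(triisopropylsilyloxy)phenyl]-2-vinylpropane-1,3-diol
Product: 5 (1R,2S)-1-[3,5-dimethoxy-4-(triisopropylsilyloxy)phenyl]-2-[(triisopropylsilyloxy)methyl]but-3-en-1-ol
Conditions: TIPSCl (1.1 equiv), imidazole (2.2 equiv), DMF, 0 °C → rt
Reagents that add atoms: triisopropylsilyl chloride, CC(C)[Si](Cl)(C(C)C)C(C)C
Why: The bulky silyl chloride reacts only at the primary hydroxyl and leaves the hindered benzylic one free, and TIPS is used instead of TBS because it does not migrate to the neighbouring alkoxide in step 7.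

Step 4
Reactants: 6 3,5-dihydroxybenzaldehyde
Product: 7 3,5-bis(triisopropylsilyloxy)benzaldehyde
Conditions: TIPSCl (2.3 equiv), imidazole (5 equiv), DMF, rt
Reagents that add atoms: triisopropylsilyl chloride, CC(C)[Si](Cl)(C(C)C)C(C)C
Why: Exhaustive phenol silylation gives a resorcinol unit that tolerates organolithium, Pd, alkoxide and 200 °C conditions and is released by fluoride at the end.

Step 5
Reactants: 7 3,5-bis(triisopropylsilyloxy)benzaldehyde; 8 bis(pinacolatoboryl)methane
Product: 10 (E)-2-[3,5-bis(triisopropylsilyloxy)styryl]-4,4,5,5-tetramethyl-1,3,2-dioxaborolane, via lithiated diboronate 9 (not isolated)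
Conditions: 8 (1.2 equiv), LiTMP (1.2 equiv), THF, 0 °C, 10 min; then 7, −78 °C → rt
Reagents that add atoms: none
Why: Boron–Wittig olefination, in which the α-boryl carbanion adds to the aldehyde and syn B–O elimination from the less hindered adduct gives the trans alkenyl boronate in one step.

Step 6
Reactants: 10 (E)-2-[3,5-bis(triisopropylsilyloxy)styryl]-4,4,5,5-tetramethyl-1,3,2-dioxaborolane; 11 3,6-dichloro-4-methoxypyridazine
Product: 12 3-chloro-4-methoxy-6-[(E)-3,5-bis(triisopropylsilyloxy)styryl]pyridazine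
Conditions: Pd(dppf)Cl2 (5 mol %), K3PO4 (2 equiv), 1,4-dioxane/H2O 9:1, 70 °C; 11 in 1.3-fold excess
Reagents that add atoms: none
Why: Suzuki–Miyaura mono-coupling with retention of the E geometry, in which oxidative addition is expected at C6–Cl because C3–Cl is flanked and mesomerically deactivated by the ortho methoxy group (the regiochemistry is confirmed by an NOE between H5 and the vinyl proton).

Step 7
Reactants: 5 (1R,2S)-1-[3,5-dimethoxy-4-(triisopropylsilyloxy)phenyl]-2-[(triisopropylsilyloxy)methyl]but-3-en-1-ol; 12 3-chloro-4-methoxy-6-[(E)-3,5-bis(triisopropylsilyloxy)styryl]pyridazine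
Product: 14 3-{[(1R,2S)-1-aryl-2-(TIPSO-methyl)but-3-en-1-yl]oxy}-4-methoxy-6-[(E)-3,5-bis(TIPSO)styryl]pyridazine, via sodium alkoxide 13 (not isolated)
Conditions: NaH (1.2 equiv), THF, 0 °C; then 12, 15-crown-5 (cat.), 0 → 55 °C
Reagents that add atoms: none
Why: SNAr (addition–elimination) of the alkoxide at the azine C3–Cl, which is now the only chloride, and since no bond to either stereocentre is broken both configurations are retained.

Step 8
Reactants: 14 3-{[(1R,2S)-1-aryl-2-(TIPSO-methyl)but-3-en-1-yl]oxy}-4-methoxy-6-[(E)-3,5-bis(TIPSO)styryl]pyridazine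
Product: 17 (2R,3S)-tetra-O-TIPS-gnetucleistol F, via diazene cycloadduct 15 (not isolated), via cyclohexadiene 16 (not isolated)
Conditions: degassed 1,2-dichlorobenzene (0.01 M), BHT (cat.), sealed tube, 200–210 °C; then cool to 0 °C, DDQ (1.05 equiv), 15 min
Reagents that add atoms: none
Why: Proposed new method: the tethered terminal alkene adds across C3/C6 of the pyridazine in an intramolecular inverse-electron-demand Diels–Alder reaction that closes the furan ring and the carbocycle together, cycloreversion expels N2, and DDQ dehydrogenates the resulting cyclohexadiene to the arene (pyridazine C3/C4/C5/C6 become C7a/C7/C6/C5 and the vinyl carbons become C3a/C4), the closest known reactions being the thermal alkyne–1,2-diazine cycloadditions that give indolines and 2,3-dihydrobenzofurans and the allyl-ether–pyridazine cycloadditions; C2 and C3 are carried over unchanged from 5, the anti arrangement becomes trans, and the transient C3a centre is erased on aromatisation.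

Step 9
Reactants: 17 (2R,3S)-tetra-O-TIPS-gnetucleistol F
Product: 18 gnetucleistol F
Conditions: TBAF (6 equiv), AcOH (4 equiv), THF, 0 °C → rt
Reagents that add atoms: none
Why: Fluoride-induced cleavage of the three aryl and one primary alkyl silyl ethers, buffered with acetic acid so that no free para-phenoxide can open the dihydrofuran through a quinone methide and erode the trans configuration.

**Compound list**

In 15 and 16 the new sp3 centres are transient and left undefined (diastereomer mixture). "Aryl" in short names means 3,5-dimethoxy-4-(triisopropylsilyloxy)phenyl.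

1 | syringaldehyde (4-hydroxy-3,5-dimethoxybenzaldehyde) | COc1cc(C=O)cc(OC)c1O | starting material
2 | 3,5-dimethoxy-4-(triisopropylsilyloxy)benzaldehyde | COc1cc(C=O)cc(OC)c1O[Si](C(C)C)(C(C)C)C(C)C | intermediate
3 | 4-vinyl-1,3-dioxolan-2-one (vinyl ethylene carbonate, racemic) | C=CC1COC(=O)O1 | starting material
4 | (1R,2S)-1-[3,5-dimethoxy-4-(triisopropylsilyloxy)phenyl]-2-vinylpropane-1,3-diol (anti) | COc1cc([C@H](O)[C@H](CO)C=C)cc(OC)c1O[Si](C(C)C)(C(C)C)C(C)C | intermediate
5 | (1R,2S)-1-[3,5-dimethoxy-4-(triisopropylsilyloxy)phenyl]-2-[(triisopropylsilyloxy)methyl]but-3-en-1-ol | COc1cc([C@H](O)[C@H](CO[Si](C(C)C)(C(C)C)C(C)C)C=C)cc(OC)c1O[Si](C(C)C)(C(C)C)C(C)C | intermediate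
6 | 3,5-dihydroxybenzaldehyde | O=Cc1cc(O)cc(O)c1 | starting material
7 | 3,5-bis(triisopropylsilyloxy)benzaldehyde | O=Cc1cc(O[Si](C(C)C)(C(C)C)C(C)C)cc(O[Si](C(C)C)(C(C)C)C(C)C)c1 | intermediate
8 | bis(pinacolatoboryl)methane | CC1(C)OB(CB2OC(C)(C)C(C)(C)O2)OC1(C)C | starting material
9 | lithio-bis(pinacolatoboryl)methane | [Li]C(B1OC(C)(C)C(C)(C)O1)B1OC(C)(C)C(C)(C)O1 | intermediate (not isolated)
10 | (E)-2-[3,5-bis(triisopropylsilyloxy)styryl]-4,4,5,5-tetramethyl-1,3,2-dioxaborolane | CC1(C)OB(/C=C/c2cc(O[Si](C(C)C)(C(C)C)C(C)C)cc(O[Si](C(C)C)(C(C)C)C(C)C)c2)OC1(C)C | intermediate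
11 | 3,6-dichloro-4-methoxypyridazine | COc1cc(Cl)nnc1Cl | starting material
12 | 3-chloro-4-methoxy-6-[(E)-3,5-bis(triisopropylsilyloxy)styryl]pyridazine | COc1cc(/C=C/c2cc(O[Si](C(C)C)(C(C)C)C(C)C)cc(O[Si](C(C)C)(C(C)C)C(C)C)c2)nnc1Cl | intermediate
13 | sodium (1R,2S)-1-aryl-2-[(triisopropylsilyloxy)methyl]but-3-en-1-olate | COc1cc([C@H]([O-])[C@H](CO[Si](C(C)C)(C(C)C)C(C)C)C=C)cc(OC)c1O[Si](C(C)C)(C(C)C)C(C)C.[Na+] | intermediate (not isolated)
14 | 3-{[(1R,2S)-1-aryl-2-[(triisopropylsilyloxy)methyl]but-3-en-1-yl]oxy}-4-methoxy-6-[(E)-3,5-bis(triisopropylsilyloxy)styryl]pyridazine | COc1cc(/C=C/c2cc(O[Si](C(C)C)(C(C)C)C(C)C)cc(O[Si](C(C)C)(C(C)C)C(C)C)c2)nnc1O[C@@H](c1cc(OC)c(O[Si](C(C)C)(C(C)C)C(C)C)c(OC)c1)[C@H](CO[Si](C(C)C)(C(C)C)C(C)C)C=C | intermediate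
15 | 2,3-diazabicyclo[2.2.2]octa-2,5-diene cycloadduct fused to the new tetrahydrofuran ring | COC1=CC2(/C=C/c4cc(O[Si](C(C)C)(C(C)C)C(C)C)cc(O[Si](C(C)C)(C(C)C)C(C)C)c4)N=NC13O[C@@H](c5cc(OC)c(O[Si](C(C)C)(C(C)C)C(C)C)c(OC)c5)[C@H](CO[Si](C(C)C)(C(C)C)C(C)C)C3C2 | intermediate (not isolated)
16 | (2R,3S)-2-aryl-7-methoxy-5-[(E)-3,5-bis(triisopropylsilyloxy)styryl]-3-[(triisopropylsilyloxy)methyl]-2,3,3a,4-tetrahydrobenzofuran | COC1=C2O[C@@H](c3cc(OC)c(O[Si](C(C)C)(C(C)C)C(C)C)c(OC)c3)[C@H](CO[Si](C(C)C)(C(C)C)C(C)C)C2CC(/C=C/c4cc(O[Si](C(C)C)(C(C)C)C(C)C)cc(O[Si](C(C)C)(C(C)C)C(C)C)c4)=C1 | intermediate (not isolated)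
17 | (2R,3S)-2-aryl-7-methoxy-5-[(E)-3,5-bis(triisopropylsilyloxy)styryl]-3-[(triisopropylsilyloxy)methyl]-2,3-dihydrobenzofuran | COc1cc([C@@H]2Oc3c(OC)cc(/C=C/c4cc(O[Si](C(C)C)(C(C)C)C(C)C)cc(O[Si](C(C)C)(C(C)C)C(C)C)c4)cc3[C@H]2CO[Si](C(C)C)(C(C)C)C(C)C)cc(OC)c1O[Si](C(C)C)(C(C)C)C(C)C | intermediate
18 | gnetucleistol F, (2R,3S) | COc1cc([C@@H]2Oc3c(OC)cc(/C=C/c4cc(O)cc(O)c4)cc3[C@H]2CO)cc(OC)c1O | target

**Step count**

Total: 9 steps. Longest linear sequence: 6 steps (1 → 2 → 4 → 5 → 14 → 17 → 18, or equally 6 → 7 → 10 → 12 → 14 → 17 → 18).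

**Three steps most likely to fail**

Step 8 (cycloaddition, N2 loss and aromatisation). The pyridazine carries two alkoxy donors, so the cycloaddition may need temperatures at which the benzylic heteroaryl ether eliminates, and the arene only forms if the dihydro intermediate is oxidised cleanly. The fallback changes the dienophile to a terminal alkyne, the directly precedented partner for 1,2-diazines, which aromatises by N2 loss alone. It sets out from 5 and returns at 17. The secondary hydroxyl of 5 is capped (TESOTf, 2,6-lutidine) to give the triethylsilyl ether F1. The vinyl group is cleaved (OsO4 cat., NaIO4, 2,6-lutidine, dioxane/H2O) to the aldehyde F2. Ohira–Bestmann homologation (dimethyl (1-diazo-2-oxopropyl)phosphonate, K2CO3, MeOH, 0 °C) gives the terminal alkyne F3. PPTS in MeOH removes the triethylsilyl group to give the alkynol F4. SNAr with 12 (NaH, THF) gives the alkynyl pyridazinyl ether F5. Heating F5 (1,3,5-triisopropylbenzene, 200–230 °C) passes through the bicyclic diazene adduct F6 and gives 17 directly, without oxidant.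

Step 6 (site selectivity of the Suzuki coupling). If oxidative addition is not clean at C6, the two chlorides are differentiated by another mechanism and the order of bond formation is inverted. The fallback sets out from 5 (as its alkoxide 13) and 11 and returns at 14. SNAr in toluene, where sodium chelation by the methoxy oxygen and N2 should steer the alkoxide ortho to the methoxy group, gives the chloropyridazinyl ether F7. Its single remaining chloride is then coupled with boronate 10 under the Suzuki conditions of step 6 to give 14. The regiochemistry of F7 needs the same NOE check as 12.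

Step 7 (SNAr of a hindered secondary alkoxide on a donor-substituted monochloride, with aryl silyl ethers present). If substitution is slow or silyl transfer intervenes, the electrophile is changed to a sulfone, which reacts at low temperature. The fallback sets out from 12 and returns at 14. NaSMe in THF gives the methyl sulfide F8. Oxone in buffered THF/MeOH/H2O, which leaves the stilbene untouched, gives the methyl sulfone F9. Alkoxide 13 displaces methanesulfinate from F9 at −20 °C to give 14.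

**Further compounds**

F1 | step 8 | triethylsilyl ether of 5: (1R,2S)-1-aryl-1-(triethylsilyloxy)-2-[(triisopropylsilyloxy)methyl]but-3-ene | COc1cc([C@H](O[Si](CC)(CC)CC)[C@H](CO[Si](C(C)C)(C(C)C)C(C)C)C=C)cc(OC)c1O[Si](C(C)C)(C(C)C)C(C)C
F2 | step 8 | (2S,3R)-3-aryl-3-(triethylsilyloxy)-2-[(triisopropylsilyloxy)methyl]propanal | COc1cc([C@H](O[Si](CC)(CC)CC)[C@H](CO[Si](C(C)C)(C(C)C)C(C)C)C=O)cc(OC)c1O[Si](C(C)C)(C(C)C)C(C)C
F3 | step 8 | (1R,2S)-1-aryl-1-(triethylsilyloxy)-2-[(triisopropylsilyloxy)methyl]but-3-yne | COc1cc([C@H](O[Si](CC)(CC)CC)[C@H](CO[Si](C(C)C)(C(C)C)C(C)C)C#C)cc(OC)c1O[Si](C(C)C)(C(C)C)C(C)C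
F4 | step 8 | (1R,2S)-1-aryl-2-[(triisopropylsilyloxy)methyl]but-3-yn-1-ol | COc1cc([C@H](O)[C@H](CO[Si](C(C)C)(C(C)C)C(C)C)C#C)cc(OC)c1O[Si](C(C)C)(C(C)C)C(C)C
F5 | step 8 | 3-{[(1R,2S)-1-aryl-2-[(triisopropylsilyloxy)methyl]but-3-yn-1-yl]oxy}-4-methoxy-6-[(E)-3,5-bis(triisopropylsilyloxy)styryl]pyridazine | COc1cc(/C=C/c2cc(O[Si](C(C)C)(C(C)C)C(C)C)cc(O[Si](C(C)C)(C(C)C)C(C)C)c2)nnc1O[C@@H](c1cc(OC)c(O[Si](C(C)C)(C(C)C)C(C)C)c(OC)c1)[C@H](CO[Si](C(C)C)(C(C)C)C(C)C)C#C
F6 | step 8 | 2,3-diazabicyclo[2.2.2]octa-2,5,7-triene adduct fused to the dihydrofuran ring | COC1=CC2(/C=C/c4cc(O[Si](C(C)C)(C(C)C)C(C)C)cc(O[Si](C(C)C)(C(C)C)C(C)C)c4)N=NC13O[C@@H](c5cc(OC)c(O[Si](C(C)C)(C(C)C)C(C)C)c(OC)c5)[C@H](CO[Si](C(C)C)(C(C)C)C(C)C)C3=C2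
F7 | step 6 | 6-chloro-3-{[(1R,2S)-1-aryl-2-[(triisopropylsilyloxy)methyl]but-3-en-1-yl]oxy}-4-methoxypyridazine | COc1cc(Cl)nnc1O[C@@H](c1cc(OC)c(O[Si](C(C)C)(C(C)C)C(C)C)c(OC)c1)[C@H](CO[Si](C(C)C)(C(C)C)C(C)C)C=C
F8 | step 7 | 4-methoxy-3-(methylthio)-6-[(E)-3,5-bis(triisopropylsilyloxy)styryl]pyridazine | COc1cc(/C=C/c2cc(O[Si](C(C)C)(C(C)C)C(C)C)cc(O[Si](C(C)C)(C(C)C)C(C)C)c2)nnc1SC
F9 | step 7 | 4-methoxy-3-(methylsulfonyl)-6-[(E)-3,5-bis(triisopropylsilyloxy)styryl]pyridazine | COc1cc(/C=C/c2cc(O[Si](C(C)C)(C(C)C)C(C)C)cc(O[Si](C(C)C)(C(C)C)C(C)C)c2)nnc1S(C)(=O)=O
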